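**Retrosynthetic overview**
- Target ⇒ late Shi epoxidation of C3=C4, tin-directed acetylation of the C7 hydroxyl and α-methylenation of a (3E)-cembrene 16,12-olide.
- Fourteen-membered carbocycle ⇒ ring-closing metathesis of an ε-lactone diene; ε-lactone ⇒ Baeyer–Villiger ring expansion of a 2,2,5-trisubstituted cyclohexanone (the quaternary carbon migrates with retention and becomes C12–O).
- Cyclohexanone ⇒ CuH conjugate reduction (sets C1) of an enone aldol adduct; the aldol (sets C11 and C12, new boron-controlled step) joins 3-allyl-6-methylcyclohexenone and a C4–C11 acetonide aldehyde.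
- Aldehyde ⇒ Grignard addition, Johnson–Claisen (E-alkene), Shi epoxidation–lactonisation (C7/C8 anti), acetonide, half-reduction.
- Ring order: six-membered carbocycle (bought) → seven-membered lactone (ring expansion) → fourteen-membered carbocycle (metathesis) → oxirane.

Assumption: racemic 4-methylcyclohex-2-en-1-one and 4-bromo-2-methylbut-1-ene are bought; atom labels C1–C20 are cembrane numbers of the target (C15 = lactone α-carbon on C1, C16 = lactone C=O on the C12 oxygen, C17 = exocyclic CH2, C18/C19/C20 = methyls on C4/C8/C12).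

Step 1
Reactants: 1 methacrolein; 2 4-bromo-2-methylbut-1-ene
Product: 4 2,6-dimethylhepta-1,6-dien-3-ol (racemic), via homoallyl Grignard reagent 3 (not isolated)
Conditions: Mg, THF, rt; then 1, 0 °C; aq. NH4Cl
Reagents that add atoms: none
Why: Grignard 1,2-addition to the enal carbonyl gives the isopropenyl carbinol, whose racemic centre is erased in step 2.

Step 2
Reactants: 4 2,6-dimethylhepta-1,6-dien-3-ol; 5 trimethyl orthoacetate
Product: 7 methyl (4E)-4,8-dimethylnona-4,8-dienoate, via ketene acetal 6 (not isolated)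
Conditions: 5 (5 equiv), EtCO2H (cat.), 110 → 140 °C, MeOH distilled off
Reagents that add atoms: none
Why: Johnson–Claisen rearrangement through a chair transition state with the side chain equatorial gives the (E)-trisubstituted C7=C8 alkene (typically >95:5) and adds C10 and C11 as the ester arm.

Step 3
Reactants: 7 methyl (4E)-4,8-dimethylnona-4,8-dienoate
Product: 9 (5S)-5-[(1R)-1-hydroxy-5-methylhex-5-en-1-yl]-5-methyloxolan-2-one, via epoxy ester 8 (not isolated)
Conditions: D-fructose-derived Shi ketone (0.3 equiv), KHSO5 (Oxone, 1.3 equiv), K2CO3, Bu4NHSO4, MeCN–(MeO)2CH2–aq. Na2B4O7 buffer, 0 °C; then CSA (cat.), wet CH2Cl2, rt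
Reagents that add atoms: potassium peroxymonosulfate, [K+].[O-]S(=O)(=O)OO; water, O
Why: Shi asymmetric epoxidation (spiro transition state, trisubstituted alkene preferred over the 1,1-disubstituted one) gives the (7R,8R)-epoxide, and acid-triggered 5-exo attack of the ester carbonyl at the tertiary epoxide carbon with inversion sets 8S while C7 stays R (net anti-dioxygenation).

Step 4
Reactants: 9 (5S)-5-[(1R)-1-hydroxy-5-methylhex-5-en-1-yl]-5-methyloxolan-2-one
Product: 10 methyl 3-[(4S,5R)-2,2,4-trimethyl-5-(3-methylbut-3-en-1-yl)-1,3-dioxolan-4-yl]propanoate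
Conditions: Me2C(OMe)2, MeOH, CSA (cat.), rt → 40 °C
Reagents that add atoms: 2,2-dimethoxypropane, CC(C)(OC)OC; methanol, CO
Why: Acid-catalysed lactone methanolysis is pulled forward by trapping the freed 7,8-diol as its acetonide (transacetalisation), with no stereocentre touched.

Step 5
Reactants: 10 methyl 3-[(4S,5R)-2,2,4-trimethyl-5-(3-methylbut-3-en-1-yl)-1,3-dioxolan-4-yl]propanoate
Product: 11 3-[(4S,5R)-2,2,4-trimethyl-5-(3-methylbut-3-en-1-yl)-1,3-dioxolan-4-yl]propanal
Conditions: iBu2AlH (1.1 equiv), CH2Cl2, −78 °C; MeOH, aq. KNaC4H4O6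
Reagents that add atoms: none
Why: Half-reduction of the ester with iBu2AlH stops at the aluminium hemiacetal at −78 °C, which gives the aldehyde on work-up.

Step 6
Reactants: 12 4-methylcyclohex-2-en-1-one (racemic); 13 allylmagnesium bromide
Product: 14 4-methyl-1-(prop-2-en-1-yl)cyclohex-2-en-1-ol (racemic diastereomer mixture)
Conditions: THF, −78 → 0 °C; aq. NH4Cl
Reagents that add atoms: none
Why: Allyl Grignard reagents add 1,2 to enone carbonyls, giving the tertiary bis-allylic alcohol.

Step 7
Reactants: 14 4-methyl-1-(prop-2-en-1-yl)cyclohex-2-en-1-ol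
Product: 15 6-methyl-3-(prop-2-en-1-yl)cyclohex-2-en-1-one (racemic)
Conditions: pyridinium chlorochromate [C5H5NH][CrO3Cl] (2 equiv), SiO2, CH2Cl2, rt
Reagents that add atoms: none
Why: Babler–Dauben oxidative transposition (1,3-shift of the tertiary allylic chromate ester, then oxidation) moves the carbonyl so that the methyl-bearing carbon becomes the α′ position, whose centre is planarised in step 8.

Step 8
Reactants: 15 6-methyl-3-(prop-2-en-1-yl)cyclohex-2-en-1-one; 11 3-[(4S,5R)-2,2,4-trimethyl-5-(3-methylbut-3-en-1-yl)-1,3-dioxolan-4-yl]propanal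
Product: 18 (6R)-6-{(1R)-1-hydroxy-3-[(4S,5R)-2,2,4-trimethyl-5-(3-methylbut-3-en-1-yl)-1,3-dioxolan-4-yl]propyl}-6-methyl-3-(prop-2-en-1-yl)cyclohex-2-en-1-one, via lithium dienolate 16 (not isolated), via boron dienolate 17 (not isolated)
Conditions: LiN(iPr)2, THF, −78 °C; (R,R)-2-bromo-4,5-diphenyl-1,3-ditosyl-1,3,2-diazaborolidine, CH2Cl2, −78 → −40 °C; 11, −78 °C; MeOH, pH 7 buffer, H2O2, 0 °C
Reagents that add atoms: none
Why: Proposed new method: Li→B exchange of the kinetic α′-dienolate 16 with Corey's C2-symmetric diazaborolidinyl bromide gives boron dienolate 17, which adds to 11 through a tight Zimmerman–Traxler chair in which the ring CH2 (trans to O) ends anti and the methyl (cis to O) ends syn to the new carbinol, so C11 and C12 form together in the 11R*,12R* relationship while the N-sulfonyl groups of the controller block one aldehyde face to make it 11R,12R (the reagent antipode is to be confirmed on a model aldehyde); the closest known reaction type is the Corey diazaborolidine-controlled enantioselective boron aldol of ketone and thioester enolates, not yet shown for a tetrasubstituted dienolate that forms a quaternary centre.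

Step 9
Reactants: 18 aldol enone
Product: 19 (2R,5R)-2-{(1R)-1-hydroxy-3-[(4S,5R)-2,2,4-trimethyl-5-(3-methylbut-3-en-1-yl)-1,3-dioxolan-4-yl]propyl}-2-methyl-5-(prop-2-en-1-yl)cyclohexan-1-one
Conditions: Cu(OAc)2·H2O (5 mol %), (S)-DTBM-SEGPHOS (5 mol %), (EtO)2MeSiH, t-BuOH, toluene, 0 °C; aq. NH4Cl
Reagents that add atoms: none
Why: Buchwald–Lipshutz asymmetric CuH conjugate reduction delivers hydride to C1 on the face that leaves the allyl group trans to the C12 side chain (1R), and the ligand antipode is chosen so that it matches the substrate's own bias (axial hydride attack on the half-chair with the large side chain equatorial).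

Step 10
Reactants: 19 cyclohexanone
Product: 20 (4R,7R)-7-{(1R)-1-hydroxy-3-[(4S,5R)-2,2,4-trimethyl-5-(3-methylbut-3-en-1-yl)-1,3-dioxolan-4-yl]propyl}-7-methyl-4-(prop-2-en-1-yl)oxepan-2-one
Conditions: (Me3SiO)2 (2.5 equiv), Me3SiOSO2CF3 (0.2 equiv), CH2Cl2, −40 → 0 °C; aq. citric acid–THF
Reagents that add atoms: bis(trimethylsilyl) peroxide, C[Si](C)(C)OO[Si](C)(C)C
Why: Baeyer–Villiger ring expansion (Criegee 1,2-shift) in which the quaternary α-carbon migrates to oxygen in preference to CH2 and with retention, turning the C12 carbon centre into the tertiary lactone C–O centre (12R), while the silyl peroxide/silyl triflate system oxidises the ketone without epoxidising either C=C bond.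

Step 11
Reactants: 20 ε-lactone diene
Product: 21 (1R,3E,7R,8S,11R,12R)-11-hydroxy-7,8-(isopropylidenedioxy)-17-norcembr-3-en-16,12-olide
Conditions: second-generation Grubbs catalyst RuCl2(=CHPh)(H2IMes)(PCy3) (10 mol %), toluene (1 mM), 80 °C, Ar sparge
Reagents that add atoms: none
Why: Ring-closing metathesis at high dilution joins the allyl and 2-methylallyl termini into the fourteen-membered ring, and the trisubstituted alkene is expected as the less strained E isomer, though this is unproven for this ring; it is done after the ring expansion so that the flexible seven-membered lactone, not the chair ketone, carries the trans-disposed arms.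

Step 12
Reactants: 21 macrocyclic lactone
Product: 24 (1R,3E,7R,8S,11R,12R)-11-hydroxy-7,8-(isopropylidenedioxy)cembra-3,15(17)-dien-16,12-olide, via Mannich base 22 (not isolated), via methiodide 23 (not isolated)
Conditions: LiN(SiMe3)2 (2.5 equiv), THF, −78 °C; CH2=NMe2 I, −78 → 0 °C; MeI, MeOH, rt; aq. NaHCO3, CH2Cl2
Reagents that add atoms: N,N-dimethylmethyleneiminium iodide, C=[N+](C)C.[I-]
Why: Eschenmoser methylenation, in which the lactone enolate (C15 is the only enolisable position) undergoes a Mannich reaction and N-methylation then E1cB loss of trimethylamine gives the exocyclic methylene; it follows the metathesis so the acrylate-type alkene cannot compete in ring closure.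

Step 13
Reactants: 24 acetonide α-methylene lactone
Product: 25 (1R,3E,7R,8S,11R,12R)-7,8,11-trihydroxycembra-3,15(17)-dien-16,12-olide
Conditions: 80% aq. AcOH, 45 °C
Reagents that add atoms: none
Why: Acid hydrolysis of the isopropylidene acetal frees the 7,8-diol before the acid-sensitive epoxide exists.

Step 14
Reactants: 25 triol
Product: 26 (1R,3E,7R,8S,11R,12R)-7-acetoxy-8,11-dihydroxycembra-3,15(17)-dien-16,12-olide
Conditions: Me2SnCl2 (5 mol %), AcCl (1.2 equiv), K2CO3, THF, rt
Reagents that add atoms: acetyl chloride, CC(Cl)=O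
Why: Tin-catalysed regioselective monoacylation of a 1,2-diol, in which the dimethyltin centre chelates the 7,8-diol and activates its less hindered secondary oxygen (C7), so the isolated C11 alcohol and the tertiary C8 alcohol stay free.

Step 15
Reactants: 26 monoacetate
Product: 27 (1R,3S,4S,7R,8S,11R,12R)-7-acetoxy-3,4-epoxy-8,11-dihydroxycembr-15(17)-en-16,12-olide (target)
Conditions: ent-Shi ketone (from L-fructose, 0.5 equiv), KHSO5 (Oxone), K2CO3, Bu4NHSO4, MeCN–(MeO)2CH2–aq. Na2B4O7 buffer, 0 °C
Reagents that add atoms: potassium peroxymonosulfate, [K+].[O-]S(=O)(=O)OO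
Why: Shi asymmetric epoxidation with the enantiomeric ketone delivers oxygen under catalyst control to the only electron-rich alkene to give the (3S,4S)-oxirane (a macrocyclic facial bias could oppose the catalyst); the methylene lactone is inert to the dioxirane and the acylated C7 oxygen can no longer open the epoxide transannularly.

**Compound list**
1 | methacrolein | CC(=C)C=O | starting material
2 | 4-bromo-2-methylbut-1-ene | C=C(C)CCBr | starting material
3 | (3-methylbut-3-en-1-yl)magnesium bromide | C=C(C)CC[Mg]Br | intermediate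
4 | 2,6-dimethylhepta-1,6-dien-3-ol (racemic) | C=C(C)C(O)CCC(C)=C | intermediate
5 | trimethyl orthoacetate | CC(OC)(OC)OC | starting material
6 | 3-[(1-methoxyethenyl)oxy]-2,6-dimethylhepta-1,6-diene | C=C(OC)OC(CCC(C)=C)C(C)=C | intermediate
7 | methyl (4E)-4,8-dimethylnona-4,8-dienoate | COC(=O)CC/C(C)=C/CCC(C)=C | intermediate
8 | methyl 3-[(2R,3R)-2-methyl-3-(3-methylbut-3-en-1-yl)oxiran-2-yl]propanoate | COC(=O)CC[C@@]1(C)O[C@@H]1CCC(C)=C | intermediate
9 | (5S)-5-[(1R)-1-hydroxy-5-methylhex-5-en-1-yl]-5-methyloxolan-2-one | C=C(C)CC[C@@H](O)[C@]1(C)CCC(=O)O1 | intermediate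
10 | methyl 3-[(4S,5R)-2,2,4-trimethyl-5-(3-methylbut-3-en-1-yl)-1,3-dioxolan-4-yl]propanoate | COC(=O)CC[C@]1(C)OC(C)(C)O[C@@H]1CCC(C)=C | intermediate
11 | 3-[(4S,5R)-2,2,4-trimethyl-5-(3-methylbut-3-en-1-yl)-1,3-dioxolan-4-yl]propanal | O=CCC[C@]1(C)OC(C)(C)O[C@@H]1CCC(C)=C | intermediate
12 | 4-methylcyclohex-2-en-1-one (racemic) | CC1CCC(=O)C=C1 | starting material
13 | allylmagnesium bromide | C=CC[Mg]Br | starting material
14 | 4-methyl-1-(prop-2-en-1-yl)cyclohex-2-en-1-ol (racemic mixture) | C=CCC1(O)C=CC(C)CC1 | intermediate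
15 | 6-methyl-3-(prop-2-en-1-yl)cyclohex-2-en-1-one (racemic) | C=CCC1=CC(=O)C(C)CC1 | intermediate
16 | cross-conjugated lithium dienolate of 15 | C=CCC1=CC(O[Li])=C(C)CC1 | intermediate
17 | boron dienolate of 15 on the (R,R)-4,5-diphenyl-1,3-ditosyl-1,3,2-diazaborolidine unit | C=CCC1=CC(OB2N(S(=O)(=O)c3ccc(C)cc3)[C@H](c3ccccc3)[C@@H](c3ccccc3)N2S(=O)(=O)c3ccc(C)cc3)=C(C)CC1 | intermediate
18 | (6R)-6-{(1R)-1-hydroxy-3-[(4S,5R)-2,2,4-trimethyl-5-(3-methylbut-3-en-1-yl)-1,3-dioxolan-4-yl]propyl}-6-methyl-3-(prop-2-en-1-yl)cyclohex-2-en-1-one | C=CCC1=CC(=O)[C@](C)(CC1)[C@H](O)CC[C@]1(C)OC(C)(C)O[C@@H]1CCC(C)=C | intermediate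
19 | (2R,5R)-2-{(1R)-1-hydroxy-3-[(4S,5R)-2,2,4-trimethyl-5-(3-methylbut-3-en-1-yl)-1,3-dioxolan-4-yl]propyl}-2-methyl-5-(prop-2-en-1-yl)cyclohexan-1-one | O=C1C[C@@H](CC=C)CC[C@]1(C)[C@H](O)CC[C@]2(C)OC(C)(C)O[C@@H]2CCC(C)=C | intermediate
20 | (4R,7R)-7-{(1R)-1-hydroxy-3-[(4S,5R)-2,2,4-trimethyl-5-(3-methylbut-3-en-1-yl)-1,3-dioxolan-4-yl]propyl}-7-methyl-4-(prop-2-en-1-yl)oxepan-2-one | O=C1C[C@@H](CC=C)CC[C@@](C)(O1)[C@H](O)CC[C@]2(C)OC(C)(C)O[C@@H]2CCC(C)=C | intermediate
21 | (1R,3E,7R,8S,11R,12R)-11-hydroxy-7,8-(isopropylidenedioxy)-17-norcembr-3-en-16,12-olide | C1C(=O)O[C@]2(C)CC[C@@H]1C/C=C(C)/CC[C@H]3OC(C)(C)O[C@@]3(C)CC[C@H]2O | intermediate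
22 | (1R,3E,7R,8S,11R,12R,15RS)-17-(dimethylamino)-11-hydroxy-7,8-(isopropylidenedioxy)cembr-3-en-16,12-olide | CN(C)CC1C(=O)O[C@]2(C)CC[C@@H]1C/C=C(C)/CC[C@H]3OC(C)(C)O[C@@]3(C)CC[C@H]2O | intermediate
23 | N-methyl quaternary ammonium iodide of 22 | C[N+](C)(C)CC1C(=O)O[C@]2(C)CC[C@@H]1C/C=C(C)/CC[C@H]3OC(C)(C)O[C@@]3(C)CC[C@H]2O.[I-] | intermediate
24 | (1R,3E,7R,8S,11R,12R)-11-hydroxy-7,8-(isopropylidenedioxy)cembra-3,15(17)-dien-16,12-olide | C=C1C(=O)O[C@]2(C)CC[C@@H]1C/C=C(C)/CC[C@H]3OC(C)(C)O[C@@]3(C)CC[C@H]2O | intermediate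
25 | (1R,3E,7R,8S,11R,12R)-7,8,11-trihydroxycembra-3,15(17)-dien-16,12-olide | C=C1C(=O)O[C@]2(C)CC[C@@H]1C/C=C(C)/CC[C@@H](O)[C@@](C)(O)CC[C@H]2O | intermediate
26 | (1R,3E,7R,8S,11R,12R)-7-acetoxy-8,11-dihydroxycembra-3,15(17)-dien-16,12-olide | C=C1C(=O)O[C@]2(C)CC[C@@H]1C/C=C(C)/CC[C@@H](OC(C)=O)[C@@](C)(O)CC[C@H]2O | intermediate
27 | (1R,3S,4S,7R,8S,11R,12R)-7-acetoxy-3,4-epoxy-8,11-dihydroxycembr-15(17)-en-16,12-olide | C=C1C(=O)O[C@]2(C)CC[C@@H]1C[C@@H]1O[C@@]1(C)CC[C@@H](OC(C)=O)[C@@](C)(O)CC[C@H]2O | target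

**Totals**
Total step count: 15. Longest linear sequence: 13 steps (steps 1–5, then 8–15); steps 6–7 form the short branch.

**Three steps most likely to fail**

Step 8, the proposed boron aldol. The hindered tetrasubstituted boron dienolate may react slowly, the sense and level of induction are untested, and γ-deprotonation of 15 may compete. The fallback uses known chemistry, sets out from 15 and 11 and comes back at 18. The plain lithium aldol (LiN(iPr)2, THF, −78 °C, then 11) has no reagent control and gives 18 together with its (6S,1′S) syn diastereomer F1. The two are diastereomers because of the dioxolane centres, so they are separated by chromatography, and the simple syn/anti selectivity of this lithium enolate is likely to be modest. F1 is recycled to 15 and 11 by retro-aldol (KOtBu cat., THF, 0 °C).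

Step 10, the ring expansion beside two alkenes. The hindered ketone may be sluggish toward the silyl peroxide, or the silyl triflate may disturb the acetonide. The fallback sets out from 19 and comes back at 20. Both alkenes are masked as vicinal dibromides (pyridinium tribromide, CH2Cl2, −20 °C) to give tetrabromo ketone F2. The classical peracid Baeyer–Villiger (mCPBA, NaHCO3, CH2Cl2, rt) then gives tetrabromo lactone F3. Zn dust in AcOH–Et2O at 0 °C regenerates both alkenes and gives 20.

Step 11, the ring-closing metathesis. The E/Z ratio of the trisubstituted alkene is uncertain and oligomers may form. The fallback sets out from 19 and comes back at 21 by reversing the order of ring formation. Metathesis of the chair ketone 19 with the same ruthenium carbene gives bridged macrocyclic ketone F4. The silyl peroxide ring expansion of F4 ((Me3SiO)2, Me3SiOSO2CF3, CH2Cl2), which tolerates the trisubstituted alkene, then gives 21.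

Further compounds
F1 | step 8 | (6S)-6-{(1S)-1-hydroxy-3-[(4S,5R)-2,2,4-trimethyl-5-(3-methylbut-3-en-1-yl)-1,3-dioxolan-4-yl]propyl}-6-methyl-3-(prop-2-en-1-yl)cyclohex-2-en-1-one | C=CCC1=CC(=O)[C@@](C)(CC1)[C@@H](O)CC[C@]1(C)OC(C)(C)O[C@@H]1CCC(C)=C
F2 | step 10 | tetrabromide of 19 (2,3-dibromopropyl and 3,4-dibromo-3-methylbutyl groups, mixture at the bromo centres) | O=C1C[C@@H](CC(Br)CBr)CC[C@]1(C)[C@H](O)CC[C@]2(C)OC(C)(C)O[C@@H]2CCC(C)(Br)CBr
F3 | step 10 | tetrabromide of 20 (same dibromo groups on the oxepan-2-one) | O=C1C[C@@H](CC(Br)CBr)CC[C@@](C)(O1)[C@H](O)CC[C@]2(C)OC(C)(C)O[C@@H]2CCC(C)(Br)CBr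
F4 | step 11 | (1R,3E,7R,8S,11R,12R)-11-hydroxy-7,8-(isopropylidenedioxy)-12,16-cyclo-17-norcembr-3-en-16-one | O=C1C[C@@H]2CC[C@]1(C)[C@H](O)CC[C@]3(C)OC(C)(C)O[C@@H]3CC/C(C)=C/C2
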